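**Retrosynthetic overview**
- Feature: in the phthalide (ring A = arene C3a–C7a, ring B = lactone C1/O2/C3), C3 and C1 sit on the neighbouring arene carbons C3a and C7a, and the C7 methoxy group flanks C7a. This is the pattern left by 1,2-difunctionalisation of 3,5-dimethoxybenzyne.
- Last disconnection: the lactone C1–O2 bond and both side-chain ketones go back to an open hydroxy N,N-diisopropylbenzamide with the ketones as dioxolanes.
- Key disconnection: C3–C3a and C7a–C1, made in one flask when an enantioenriched α-lithiated O-alkyl carbamate adds to the aryne and the new C7a aryllithium takes the carbamoyl group from oxygen.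
- Fragments: the iodo triflate from 3,5-dimethoxyphenol (2 steps); the C15 bis-dioxolane carbamate from 10-bromodecan-1-ol, N,N-diisopropylcarbamoyl chloride and 2-methylfuran (4 steps).
- Ring order: ring A is bought; ring B is closed last (step 8); C3 is set in the key step.

Key step: step 7

Assumption: the sparteine-bound carbanion is taken to substitute at the aryne with retention, as non-benzylic lithiated carbamates do with most electrophiles; should inversion be found, (−)-sparteine replaces (+)-sparteine in step 7.

**Route**

Step 1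
Reactants: 1 10-bromodecan-1-ol; 2 N,N-diisopropylcarbamoyl chloride
Product: 3 10-bromodecyl N,N-diisopropylcarbamate
Conditions: iPr2NEt, DMAP (cat.), CH2Cl2, reflux
Reagents that add atoms: none
Why: O-carbamoylation (nucleophilic acyl substitution) of the primary alcohol installs the hindered carbamate that later directs the α-lithiation and meanwhile protects the hydroxyl through steps 2 to 4.

Step 2
Reactants: 4 2-methylfuran; 3 10-bromodecyl N,N-diisopropylcarbamate
Product: 6 10-(5-methylfuran-2-yl)decyl N,N-diisopropylcarbamate, via 5-methyl-2-furyllithium 5 (not isolated)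
Conditions: 4, n-BuLi, THF, 0 °C; then 3, 0 °C → rt
Reagents that add atoms: none
Why: α-Lithiation of the furan at C5 and SN2 alkylation by the primary bromide should proceed cleanly, because the hindered diisopropylcarbamate is inert to the heteroaryllithium.

Step 3
Reactants: 6 10-(5-methylfuran-2-yl)decyl N,N-diisopropylcarbamate
Product: 7 11,14-dioxopentadecyl N,N-diisopropylcarbamate
Conditions: AcOH/H2O, H2SO4 (cat.), 100 °C
Reagents that add atoms: water, O
Why: Acid-catalysed hydrolytic ring opening of a 2,5-dialkylfuran (reverse Paal–Knorr) in a water-rich medium should give the 1,4-diketone, and the diisopropylcarbamate resists aqueous acid.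

Step 4
Reactants: 7 11,14-dioxopentadecyl N,N-diisopropylcarbamate
Product: 8 10-{2-[2-(2-methyl-1,3-dioxolan-2-yl)ethyl]-1,3-dioxolan-2-yl}decyl N,N-diisopropylcarbamate
Conditions: Me3SiOCH2CH2OSiMe3, TMSOTf (cat.), CH2Cl2, −78 → −20 °C; pyridine quench
Reagents that add atoms: 1,2-bis(trimethylsilyloxy)ethane, C[Si](C)(C)OCCO[Si](C)(C)C
Why: Noyori ketalisation converts both ketones into dioxolanes under cold aprotic conditions, which excludes the acid-driven cyclodehydration of the 1,4-diketone back to a furan.

Step 5
Reactants: 9 3,5-dimethoxyphenol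
Product: 10 2-iodo-3,5-dimethoxyphenol
Conditions: N-iodosuccinimide, CH2Cl2, −78 → 0 °C
Reagents that add atoms: N-iodosuccinimide, O=C1CCC(=O)N1I
Why: Electrophilic aromatic iodination in a non-polar solvent should be delivered by the hydrogen-bonded phenol to C2 (ortho to OH, para to a methoxy group) in preference to C4 between the two methoxy groups, and any minor 4-iodo isomer is removed by chromatography.

Step 6
Reactants: 10 2-iodo-3,5-dimethoxyphenol
Product: 11 2-iodo-3,5-dimethoxyphenyl trifluoromethanesulfonate
Conditions: Tf2O, pyridine, CH2Cl2, 0 °C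
Reagents that add atoms: trifluoromethanesulfonic anhydride, O=S(=O)(OS(=O)(=O)C(F)(F)F)C(F)(F)F
Why: O-Sulfonylation of the phenol gives the ortho-iodoaryl triflate, the standard low-temperature aryne precursor.

Step 7
Reactants: 8 10-{2-[2-(2-methyl-1,3-dioxolan-2-yl)ethyl]-1,3-dioxolan-2-yl}decyl N,N-diisopropylcarbamate; 11 2-iodo-3,5-dimethoxyphenyl trifluoromethanesulfonate
Product: 15 (S)-2-[1-hydroxy-10-{2-[2-(2-methyl-1,3-dioxolan-2-yl)ethyl]-1,3-dioxolan-2-yl}decyl]-4,6-dimethoxy-N,N-diisopropylbenzamide, via sparteine-bound lithiated carbamate 12 (not isolated), via 3,5-dimethoxybenzyne 13 (not isolated), via aryllithium 14 (not isolated)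
Conditions: 8 (1.3 equiv), s-BuLi (1.25 equiv), (+)-sparteine (1.3 equiv), Et2O, −78 °C, 5 h; then 11 (1.0 equiv); then n-BuLi (1.05 equiv, syringe pump, 1 h), −78 °C; −78 → 0 °C; AcOH
Reagents that add atoms: none
Why: Proposed new method: sec-butyllithium with (+)-sparteine removes the pro-R α-proton of 8 to give carbanion 12, which is configurationally stable at −78 °C; iodine–lithium exchange on 11 by the slowly added n-butyllithium and instant loss of lithium triflate release aryne 13 in its presence, the C–Li bond of 12 adds across the strained triple bond to give aryllithium 14, and 14 attacks the carbamate carbonyl so that the tetrahedral adduct ejects the benzylic alkoxide (a 1,4 O-to-C carbamoyl shift). The closest known reactions are the carbolithiation of arynes by alkyllithiums, the stereoretentive trapping of sparteine-complexed lithiated carbamates by electrophiles, and anionic Fries-type or Parham-type carbamoyl transfers to aryllithiums. The only ring closure is the transient 5-exo-trig attack of the C7a–Li carbon on the carbamate C=O, and this five-membered hemiaminal opens again, so no ring remains in 15. The C3 stereocentre is set by the sparteine-controlled enantiotopic deprotonation and is carried into 15 by substitution with retention at the sp3 carbanion, (R)-12 giving (S)-15. Regioselectivity at the aryne is required and is secured by the C7 methoxy group, which distorts the triple bond and places the developing negative charge at C7a beside the σ-withdrawing, lithium-binding oxygen, so the carbanion bonds to C3a. Chemoselectivity over the trigger is secured by keeping n-butyllithium at vanishing concentration (exchange at iodine outruns its addition to the aryne), and both ketones are masked as dioxolanes because a furan mask would cycloadd to the aryne.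

Step 8
Reactants: 15 (S)-2-[1-hydroxy-10-{2-[2-(2-methyl-1,3-dioxolan-2-yl)ethyl]-1,3-dioxolan-2-yl}decyl]-4,6-dimethoxy-N,N-diisopropylbenzamide
Product: 16 CJ-13,015, (S)-3-(10,13-dioxotetradecyl)-5,7-dimethoxy-2-benzofuran-1(3H)-one
Conditions: 3 M HCl, 1,4-dioxane, 80 °C
Reagents that add atoms: water, O
Why: Acid-catalysed lactonisation of the twisted ortho-(hydroxyalkyl) tertiary benzamide expels diisopropylamine and the same medium hydrolyses both dioxolanes, while the water-rich acid keeps the 1,4-diketone open as in step 3 and the C3–O bond is never broken, so the configuration should be preserved.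

**Compound list**
1 | 10-bromodecan-1-ol | OCCCCCCCCCCBr | starting material
2 | N,N-diisopropylcarbamoyl chloride | CC(C)N(C(C)C)C(=O)Cl | starting material
3 | 10-bromodecyl N,N-diisopropylcarbamate | BrCCCCCCCCCCOC(=O)N(C(C)C)C(C)C | intermediate
4 | 2-methylfuran | Cc1ccco1 | starting material
5 | 5-methyl-2-furyllithium (not isolated) | [Li]c1ccc(C)o1 | intermediate
6 | 10-(5-methylfuran-2-yl)decyl N,N-diisopropylcarbamate | Cc1ccc(CCCCCCCCCCOC(=O)N(C(C)C)C(C)C)o1 | intermediate
7 | 11,14-dioxopentadecyl N,N-diisopropylcarbamate | CC(=O)CCC(=O)CCCCCCCCCCOC(=O)N(C(C)C)C(C)C | intermediate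
8 | 10-{2-[2-(2-methyl-1,3-dioxolan-2-yl)ethyl]-1,3-dioxolan-2-yl}decyl N,N-diisopropylcarbamate | CC1(CCC2(CCCCCCCCCCOC(=O)N(C(C)C)C(C)C)OCCO2)OCCO1 | intermediate
9 | 3,5-dimethoxyphenol | COc1cc(O)cc(OC)c1 | starting material
10 | 2-iodo-3,5-dimethoxyphenol | COc1cc(O)c(I)c(OC)c1 | intermediate
11 | 2-iodo-3,5-dimethoxyphenyl trifluoromethanesulfonate | COc1cc(OC)c(I)c(OS(=O)(=O)C(F)(F)F)c1 | intermediate
12 | (R)-1-lithio derivative of 8, (+)-sparteine complex (ligand not drawn; not isolated) | [Li][C@H](CCCCCCCCCC1(CCC2(C)OCCO2)OCCO1)OC(=O)N(C(C)C)C(C)C | intermediate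
13 | 3,5-dimethoxybenzyne (not isolated) | COC1=CC#CC(OC)=C1 | intermediate
14 | (S)-1-(2-lithio-3,5-dimethoxyphenyl)-10-{2-[2-(2-methyl-1,3-dioxolan-2-yl)ethyl]-1,3-dioxolan-2-yl}decyl N,N-diisopropylcarbamate (not isolated) | [Li]c1c(OC)cc(OC)cc1[C@H](CCCCCCCCCC2(CCC3(C)OCCO3)OCCO2)OC(=O)N(C(C)C)C(C)C | intermediate
15 | (S)-2-[1-hydroxy-10-{2-[2-(2-methyl-1,3-dioxolan-2-yl)ethyl]-1,3-dioxolan-2-yl}decyl]-4,6-dimethoxy-N,N-diisopropylbenzamide | COc1cc(OC)c(C(=O)N(C(C)C)C(C)C)c(c1)[C@H](CCCCCCCCCC2(CCC3(C)OCCO3)OCCO2)O | intermediate
16 | CJ-13,015, (S)-3-(10,13-dioxotetradecyl)-5,7-dimethoxy-2-benzofuran-1(3H)-one | COc1cc(OC)c2c(c1)[C@H](CCCCCCCCCC(=O)CCC(C)=O)OC2=O | target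

**Step count**
Total: 8 steps. Longest linear sequence: 6 steps (steps 1, 2, 3, 4, 7, 8).

**Steps most likely to fail**

Step 7. Several processes can divert it:
- the carbanion may exchange lithium for iodine with the aryl iodide before the trigger arrives;
- the trigger may add to the aryne;
- the aryne may be attacked at C7a;
- the aryllithium may be protonated before the carbamoyl shift;
- bond formation may run through electron transfer and erode the configuration.

The fallback uses known lithiation–borylation chemistry, sets out from 8 and returns at 16. Carbamate 8 is lithiated as in step 7 (s-BuLi, (+)-sparteine, Et2O, −78 °C) and trapped with commercial 2-(3,5-dimethoxyphenyl)-4,4,5,5-tetramethyl-1,3,2-dioxaborolane. Stereospecific 1,2-aryl migration of the boronate with loss of the carbamate (MgBr2·OEt2, Et2O, reflux) should give the secondary benzylic boronic ester F1. NaOH/H2O2 should oxidise it with retention to the (S)-benzylic alcohol F2; retention at borylation and inversion at migration lead to the same (S) sense as the key step. N-Bromosuccinimide (MeCN, 0 °C) should brominate the ring ortho to the carbinol and para to a methoxy group, giving aryl bromide F3. Deprotonation, bromine–lithium exchange (n-BuLi then t-BuLi, THF, −78 °C) and CO2 should give the hydroxy acid F4 as its lithium salt. Acidification with 2 M HCl in THF closes the lactone and hydrolyses both dioxolanes, which brings the sequence back at 16.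

Step 8. Expulsion of diisopropylamine from the doubly ortho-substituted amide may need an acid strength at which the freed 1,4-diketone starts to cyclodehydrate or to undergo aldol condensation. The fallback sets out from 15 and returns at 16. The lactone is closed while both ketones are still masked (camphorsulfonic acid, 1.2 equiv, dry toluene, 80 °C), giving the bis-dioxolane phthalide F5. The ketones are then released under mild conditions (1 M HCl, THF, rt).

Step 5. Iodination may occur at C4 between the methoxy groups or twice, giving isomers that are hard to separate. The fallback sets out from 9 and returns at 10. The phenol is converted with N,N-diethylcarbamoyl chloride (K2CO3, MeCN, reflux) into the aryl carbamate F6. Directed ortho-metalation (s-BuLi, TMEDA, THF, −78 °C) and an iodine quench at −78 °C, before any anionic Fries shift, should give the 2-iodo carbamate F7; the carbamate is the strongest director and its ortho position is also flanked by a methoxy group. NaOH in refluxing ethanol then frees phenol 10.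

**Further compounds**
F1 | step 7 | (S)-2-[1-(3,5-dimethoxyphenyl)-10-{2-[2-(2-methyl-1,3-dioxolan-2-yl)ethyl]-1,3-dioxolan-2-yl}decyl]-4,4,5,5-tetramethyl-1,3,2-dioxaborolane | CC1(C)OB(OC1(C)C)[C@@H](CCCCCCCCCC2(CCC3(C)OCCO3)OCCO2)c4cc(OC)cc(OC)c4
F2 | step 7 | (S)-1-(3,5-dimethoxyphenyl)-10-{2-[2-(2-methyl-1,3-dioxolan-2-yl)ethyl]-1,3-dioxolan-2-yl}decan-1-ol | COc1cc(OC)cc(c1)[C@H](CCCCCCCCCC2(CCC3(C)OCCO3)OCCO2)O
F3 | step 7 | (S)-1-(2-bromo-3,5-dimethoxyphenyl)-10-{2-[2-(2-methyl-1,3-dioxolan-2-yl)ethyl]-1,3-dioxolan-2-yl}decan-1-ol | COc1cc(OC)c(Br)c(c1)[C@H](CCCCCCCCCC2(CCC3(C)OCCO3)OCCO2)O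
F4 | step 7 | (S)-2-[1-hydroxy-10-{2-[2-(2-methyl-1,3-dioxolan-2-yl)ethyl]-1,3-dioxolan-2-yl}decyl]-4,6-dimethoxybenzoic acid | COc1cc(OC)c(C(=O)O)c(c1)[C@H](CCCCCCCCCC2(CCC3(C)OCCO3)OCCO2)O
F5 | step 8 | (S)-5,7-dimethoxy-3-(10-{2-[2-(2-methyl-1,3-dioxolan-2-yl)ethyl]-1,3-dioxolan-2-yl}decyl)-2-benzofuran-1(3H)-one | COc1cc(OC)c2c(c1)[C@H](CCCCCCCCCC3(CCC4(C)OCCO4)OCCO3)OC2=O
F6 | step 5 | 3,5-dimethoxyphenyl N,N-diethylcarbamate | CCN(CC)C(=O)Oc1cc(OC)cc(OC)c1
F7 | step 5 | 2-iodo-3,5-dimethoxyphenyl N,N-diethylcarbamate | CCN(CC)C(=O)Oc1cc(OC)cc(OC)c1I
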